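## The problem

Compound 27 is an open-chain 2,3-disubstituted succinic acid, numbered C1–C4 along the chain, in which C1 is a free carboxylic acid and C4 a methyl ester. C2 carries the 4-hydroxyphenyl ring (ring A) and C3 carries, through a CH2 group, the 3-hydroxy-4-prenylphenyl ring (ring B). Both stereocentres are R and sit on adjacent carbons of a freely rotating chain, so no ring can relay configuration: one centre needs an external controller, the other a second controller or 1,2-induction. Both are epimerisable (C2–H is benzylic and alpha to a carboxyl group, C3–H is alpha to the ester), and any passage through the cyclic anhydride would erase the acid/ester distinction. The prenyl group of ring B is a trisubstituted alkene ortho to a phenol: it closes to a chroman in strong acid, is hydrogenated readily and reacts with electrophilic oxidants, so it must arrive late, and the phenols need protection removable under near-neutral conditions. The feature that opens the route is the C1–C2 pair: an electron-rich para-oxygenated aryl ring on C2 next to a carbonyl carbon is what a styrene leaves behind when its aryl group shifts from C1 to C2 under an electrophilic trivalent iodine reagent in methanol. C1 then emerges as an aldehyde acetal, an oxidation level different from the ester at C4.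

## Retrosynthesis

**End game, 27 back to 24.** Only heteroatom bonds are cut. The two O–Si bonds of bis(triisopropylsilyl ether) 26 go last, because fluoride buffered with acetic acid touches neither stereocentre nor the ortho-prenylphenol. Acid 26 comes from aldehyde 25, and 25 from dimethyl acetal 24. Keeping C1 as an acetal until this point means C2 cannot enolise during the preceding cross-coupling, and the C1/C4 distinction never depends on opening an anhydride.

**Prenyl group, 24 back to 23.** The ring B aryl–CH2 bond of the prenyl group is cut, leaving aryl bromide 23. The cut is placed after the key step because the prenyl alkene would compete with the styrene for the iodane, and before the acetal hydrolysis because a basic organometallic partner is incompatible with a free acid. The forward reaction must couple an allyl–metal reagent only at its unsubstituted terminus, next to a bulky silyl ether.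

**Key disconnection, 23 back to 16 and 21.** The C2–aryl bond is cut and ring A is returned to C1, which reverts from acetal carbon to alkene carbon. This gives the (E)-styrene 16 and two molecules of methanol 21, with the lactate-derived aryl-λ3-iodane 20 as oxidant. Against cutting C2–C3 or C3–CH2 at this stage, this cut removes one stereocentre and the oxidation-level problem together, and 16 has a single, non-benzylic stereocentre. The forward step must deliver the aryl group to one face of C2. C3 exerts little bias across an E-alkene, so control is assigned to the twofold-symmetric reagent 20, and C3 ensures that any minor isomer is a separable diastereomer.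

**Ester from auxiliary, 16 back to 13.** Ester 16 comes from acid 15 and 15 from imide 13 (C–O for C–N exchange). Hydroperoxide cleavage followed by neutral O-methylation is preferred to direct methanolysis with a metal methoxide, because C3–H is flanked by a carbonyl group and a styrene and would not tolerate alkoxide.

**C3–CH2 bond, 13 back to 7 and 11.** Cutting the bond between C3 and the benzylic carbon of ring B gives imide 7 and benzylic bromide 11. The auxiliary sets C3 reliably and the electrophile is a reactive primary benzylic bromide. The forward reaction must alkylate the dienolate at its alpha carbon and not at the benzylic gamma carbon.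

**Chain, 7 back to 1, 3 and 5.** The N–acyl bond of 7 is cut to acid 4 and (R)-4-benzyl-2-oxazolidinone 5. The aryl–vinyl bond of 4 is cut to aryl iodide 2 and but-3-enoic acid 3 (Heck reaction), and 2 is the silyl ether of 4-iodophenol 1. This builds the four-carbon chain with the alkene already in the right place in one C–C bond formation.

**Ring B fragment, 11 back to 8.** Bromide 11 comes from alcohol 10, aldehyde 9 and commercial 4-bromo-3-hydroxybenzaldehyde 8 by functional-group changes only; the bromine atom is the placeholder for prenyl.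

**Oxidant, 20 back to 17 and 18.** The two I–O bonds of 20 are cut to aryl iodide 19, and the two aryl ether C–O bonds of 19 to 2-iodoresorcinol 17 and two molecules of methyl (S)-lactate 18, one for each phenol oxygen. Both steps are routine, and 19 is recovered after the key step.

## Roads not taken

**Alternative 1:** Both carboxyl carbons are disconnected (C1–C2 and C3–C4). The forward key step is a double ring-expanding carbonylation of cis-epoxide A2 to cis-anhydride A1 with [(salph)Al(THF)2][Co(CO)4].
- Merits: each C–O bond is replaced with inversion, so a cis-epoxide gives the cis-anhydride stereospecifically. Both stereocentres derive from one asymmetric epoxidation and both carbonyl carbons are introduced catalytically. It would be shorter than the chosen plan and fixes the relative configuration by mechanism.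
- Weak points: A2 is a para-acyloxy styrene oxide, and Lewis-acid activation invites benzylic ionisation, which costs stereospecificity and leads to rearranged carbonyl compounds. A1 has C1 and C4 at the same oxidation level, so methanol 21 would have to open it selectively at C4, between two carbonyl groups that differ only in an alpha-aryl versus an alpha-benzyl substituent. The cis-anhydride also epimerises easily at C2. Prenylation and pivalate removal would still follow.
- Comparison: better in step count and in the relay of relative configuration. The chosen plan never has C1 and C4 at the same oxidation level, and it uses the electron-rich ring A productively, where here it is a liability.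

**Alternative 2:** The C2–H and C3–H bonds are disconnected. The forward key step is asymmetric syn-hydrogenation of the tetrasubstituted maleic anhydride A4 to cis-anhydride A3 with [Rh(cod)2]BF4 and a chiral bisphosphine–thiourea ligand.
- Merits: A4 is available in very few steps by a Perkin-type condensation, carries the prenyl group from the start, and syn addition gives the required relative configuration in one operation. This is the shortest route.
- Weak points: a tetrasubstituted alkene with two similar flanking substituents is at the limit of enantioselective hydrogenation. The prenyl alkene must survive. A3 needs the same regioselective opening at C4 as A1, and removing the aryl acetates under basic methanol conditions risks opening the anhydride either way and epimerising C2.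
- Comparison: clearly superior in step count if the hydrogenation and ring opening both worked. The chosen plan has an unambiguous acid/ester constitution and sets each stereocentre with a separately checkable control element.

**Alternative 3:** The CH2–ring B bond is disconnected. The forward key step is conjugate addition of arylboronic acid A7 to methylene succinate A6 with [Rh(cod)Cl]2/BINAP, followed by protonation of the rhodium enolate at C3 by a phenol additive, giving A5.
- Merits: convergent; the prenyl group arrives intact with ring B; the two carboxyl groups are differentiated from the start, and one fluoride treatment would unveil 27 from A5. In convergence and handling of the prenyl group it is better than the chosen plan, and equal in carboxyl differentiation.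
- Weak points: C2–H in A6 is benzylic, alpha to an ester and allylic to the acrylate, so racemisation or migration of the alkene into full conjugation is likely under the basic aqueous conditions. A6 itself needs an asymmetric synthesis. The protonation must be controlled next to an existing centre, for which there is no firm model.
- Comparison: the chosen plan sets C3 by a robust auxiliary alkylation, creates the sensitive C2 centre late, and keeps it as a non-enolisable acetal until the cross-coupling is over.

Key step: step 12

Assumption: the (R,R) antipode 20, made from natural methyl (S)-lactate, is taken to be the reagent that bonds iodine to the Si face of C2 in 16. The sense of reagent control on this substrate has to be confirmed in the first experiment; if it is opposite, the reagent series is made from the other lactate enantiomer and nothing else changes.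

## Route

Step 1
Reactants: 1 4-iodophenol
Product: 2 triisopropyl(4-iodophenoxy)silane
Conditions: i-Pr3SiCl, imidazole, DMF, 23 °C
Reagents that add atoms: triisopropylsilyl chloride, CC(C)[Si](Cl)(C(C)C)C(C)C
Why: Silyl ether formation on a phenol; the bulky silyl group should survive amide bases at low temperature, brief aqueous hydroperoxide, sulfonic acid in cold methanol and organozinc reagents, and leaves with fluoride.

Step 2
Reactants: 2 triisopropyl(4-iodophenoxy)silane; 3 but-3-enoic acid
Product: 4 (E)-4-[4-(triisopropylsilyloxy)phenyl]but-3-enoic acid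
Conditions: Pd(OAc)2 (2 mol%), Et3N, MeCN, 80 °C
Reagents that add atoms: none
Why: Heck reaction; the aryl–palladium species adds to the terminal alkene carbon and beta-hydride elimination towards the new benzylic position gives the E-styrene, leaving the alkene beta,gamma to the carboxyl group.

Step 3
Reactants: 4 (E)-4-[4-(triisopropylsilyloxy)phenyl]but-3-enoic acid; 5 (R)-4-benzyl-2-oxazolidinone
Product: 7 (R)-4-benzyl-3-{(E)-4-[4-(triisopropylsilyloxy)phenyl]but-3-enoyl}oxazolidin-2-one, via mixed pivalic anhydride 6 (not isolated)
Conditions: t-BuCOCl, Et3N, THF, −20 °C; then 5, LiCl, −20 → 23 °C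
Reagents that add atoms: none
Why: N-Acylation of an oxazolidinone through a mixed anhydride; the LiCl-activated auxiliary attacks the less hindered carbonyl of 6, and with only an amine base present the alkene should stay out of conjugation with the carbonyl group.

Step 4
Reactants: 8 4-bromo-3-hydroxybenzaldehyde
Product: 9 4-bromo-3-(triisopropylsilyloxy)benzaldehyde
Conditions: i-Pr3SiCl, imidazole, DMF, 23 °C
Reagents that add atoms: triisopropylsilyl chloride, CC(C)[Si](Cl)(C(C)C)C(C)C
Why: Silyl ether formation on a phenol, as in step 1.

Step 5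
Reactants: 9 4-bromo-3-(triisopropylsilyloxy)benzaldehyde
Product: 10 [4-bromo-3-(triisopropylsilyloxy)phenyl]methanol
Conditions: NaBH4, MeOH/THF, 0 °C
Reagents that add atoms: none
Why: Borohydride reduction of an aryl aldehyde; the aryl bromide and the silyl ether are inert at 0 °C.

Step 6
Reactants: 10 [4-bromo-3-(triisopropylsilyloxy)phenyl]methanol
Product: 11 [2-bromo-5-(bromomethyl)phenoxy]triisopropylsilane
Conditions: CBr4, PPh3, CH2Cl2, 0 °C
Reagents that add atoms: carbon tetrabromide, BrC(Br)(Br)Br
Why: Appel reaction; a neutral conversion of the benzylic alcohol into the bromide that leaves the aryl silyl ether intact.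

Step 7
Reactants: 7 (R)-4-benzyl-3-{(E)-4-[4-(triisopropylsilyloxy)phenyl]but-3-enoyl}oxazolidin-2-one; 11 [2-bromo-5-(bromomethyl)phenoxy]triisopropylsilane
Product: 13 (R)-4-benzyl-3-{(R,E)-2-[4-bromo-3-(triisopropylsilyloxy)benzyl]-4-[4-(triisopropylsilyloxy)phenyl]but-3-enoyl}oxazolidin-2-one, via sodium (Z)-dienolate 12 (not isolated)
Conditions: NaN(SiMe3)2 (1.1 equiv), THF, −78 °C; then 11, −78 → −40 °C
Reagents that add atoms: none
Why: Evans alkylation of a chelated sodium (Z)-dienolate; the dienolate reacts at its alpha carbon, the benzyl group of the (R)-auxiliary blocks one face and the bromide enters from the other, which sets C3 as R (C(=O)N > styryl > CH2Ar > H).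

Step 8
Reactants: 13 (R)-4-benzyl-3-{(R,E)-2-[4-bromo-3-(triisopropylsilyloxy)benzyl]-4-[4-(triisopropylsilyloxy)phenyl]but-3-enoyl}oxazolidin-2-one
Product: 15 (R,E)-2-[4-bromo-3-(triisopropylsilyloxy)benzyl]-4-[4-(triisopropylsilyloxy)phenyl]but-3-enoic acid, via lithium peroxycarboxylate 14 (not isolated)
Conditions: LiOH·H2O, 30% H2O2, THF/H2O (3:1), 0 °C; then aq. Na2SO3; 1 M HCl to pH 3
Reagents that add atoms: hydrogen peroxide, OO (delivered as LiOOH)
Why: Hydroperoxide cleavage of an N-acyl oxazolidinone; HOO− is a strong nucleophile but a weak base, attacks the exocyclic carbonyl and should leave the acidic C3–H and the alkene position alone; sulfite reduces 14 to the carboxylate and auxiliary 5 is recovered.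

Step 9
Reactants: 15 (R,E)-2-[4-bromo-3-(triisopropylsilyloxy)benzyl]-4-[4-(triisopropylsilyloxy)phenyl]but-3-enoic acid
Product: 16 methyl (R,E)-2-[4-bromo-3-(triisopropylsilyloxy)benzyl]-4-[4-(triisopropylsilyloxy)phenyl]but-3-enoate
Conditions: Me3SiCHN2, MeOH/toluene (1:4), 0 → 23 °C
Reagents that add atoms: trimethylsilyldiazomethane, C[Si](C)(C)C=[N+]=[N-]
Why: O-Methylation of a carboxylic acid with a diazoalkane; no base is involved, so C3 and the beta,gamma-alkene are not disturbed.

Step 10
Reactants: 17 2-iodobenzene-1,3-diol; 18 methyl (S)-lactate (two equivalents are incorporated)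
Product: 19 dimethyl (2R,2'R)-2,2'-[(2-iodo-1,3-phenylene)bis(oxy)]dipropanoate
Conditions: 18 (2.4 equiv), PPh3 (2.4 equiv), i-PrO2CN=NCO2i-Pr (2.4 equiv), THF, 0 → 23 °C
Reagents that add atoms: methyl (S)-lactate, C[C@H](O)C(=O)OC (the second equivalent of 18, which alkylates the second phenol oxygen)
Why: Twofold Mitsunobu reaction; each of the two phenol oxygens of 17 displaces the activated hydroxyl of one molecule of 18 by SN2 with inversion, so two equivalents of the (S)-lactate give the (R,R)-diether.

Step 11
Reactants: 19 dimethyl (2R,2'R)-2,2'-[(2-iodo-1,3-phenylene)bis(oxy)]dipropanoate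
Product: 20 dimethyl (2R,2'R)-2,2'-{[2-(diacetoxy-λ3-iodanyl)-1,3-phenylene]bis(oxy)}dipropanoate
Conditions: MeCO3H (32% in AcOH), 23 °C
Reagents that add atoms: peracetic acid, CC(=O)OO; acetic acid, CC(=O)O
Why: Peracid oxidation of an aryl iodide to the aryl-λ3-iodane diacetate, the standard preparation of ArI(OAc)2 reagents; the lactate centres are not involved.

Step 12
Reactants: 16 methyl (R,E)-2-[4-bromo-3-(triisopropylsilyloxy)benzyl]-4-[4-(triisopropylsilyloxy)phenyl]but-3-enoate; 20 dimethyl (2R,2'R)-2,2'-{[2-(diacetoxy-λ3-iodanyl)-1,3-phenylene]bis(oxy)}dipropanoate; 21 methanol (two molecules are incorporated)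
Product: 23 methyl (2R,3R)-2-[4-bromo-3-(triisopropylsilyloxy)benzyl]-4,4-dimethoxy-3-[4-(triisopropylsilyloxy)phenyl]butanoate, via β-methoxyalkyl-λ3-iodane 22 (not isolated)
Conditions: 20 (1.3 equiv), TsOH·H2O (1.5 equiv), 21/CH2Cl2 (1:4), −78 → −30 °C
Reagents that add atoms: methanol, CO (the second molecule of 21, which completes the dimethyl acetal)
Why: Ligand exchange of 20 with TsOH gives an electrophilic hydroxy(tosyloxy)iodane that binds the electron-rich styrene of 16, and a first molecule of methanol opens the iodonium ion at benzylic C1 anti to iodine to give 22. Ring A then displaces aryl iodide 19 from C2 through a phenonium ion with inversion at C2, the methoxy oxygen opens the phenonium ion to an oxocarbenium ion at C1, and a second molecule of methanol captures it as the dimethyl acetal. The closest known reaction type is the oxidative rearrangement of 1,2-disubstituted aryl alkenes to 2-aryl aldehyde acetals with PhI(OH)OTs in methanol, together with its stereoselective form using lactate-derived aryl-λ3-iodanes on chalcone-type aryl alkenes. No ring is closed; the C2–aryl bond and two C–O bonds are formed. The new centre C2 is fixed by the alkene face to which iodine bonds: iodine must take the Si face of C2 so that ring A arrives on the Re face and C2 becomes R. The C3 centre exerts only a small bias across an E-alkene, so the twofold-symmetric reagent is the main control element, and because C3 is already set any minor isomer is a diastereomer removable by chromatography. The step also needs methanol to attack C1 and not C2 (secured by the para-silyloxy group), aryl migration in preference to a second methanol displacement at C2 (secured by the high migratory aptitude of the para-oxygenated ring), and no reaction elsewhere (ring B is deactivated by bromine, the methyl ester is degenerate towards methanol and a weaker neighbouring group than the solvent).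

Step 13
Reactants: 23 methyl (2R,3R)-2-[4-bromo-3-(triisopropylsilyloxy)benzyl]-4,4-dimethoxy-3-[4-(triisopropylsilyloxy)phenyl]butanoate
Product: 24 methyl (2R,3R)-4,4-dimethoxy-2-[4-(3-methylbut-2-enyl)-3-(triisopropylsilyloxy)benzyl]-3-[4-(triisopropylsilyloxy)phenyl]butanoate
Conditions: Me2C=CHCH2ZnBr (1.5 equiv; from Me2C=CHCH2Br, Zn, LiCl, THF), Pd(OAc)2 (2 mol%), CPhos (4 mol%), THF, 23 °C
Reagents that add atoms: 3-methylbut-2-enylzinc bromide, CC(C)=CC[Zn]Br (made from 1-bromo-3-methylbut-2-ene, CC(C)=CCBr)
Why: Negishi coupling of an allylic zinc halide; with a bulky biarylphosphine on palladium, reductive elimination should occur at the unsubstituted allyl terminus and give the linear prenyl arene, and at room temperature the ester, acetal and silyl ethers are not attacked; C2 is protected from enolisation by the acetal.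

Step 14
Reactants: 24 methyl (2R,3R)-4,4-dimethoxy-2-[4-(3-methylbut-2-enyl)-3-(triisopropylsilyloxy)benzyl]-3-[4-(triisopropylsilyloxy)phenyl]butanoate
Product: 25 methyl (2R,3R)-2-[4-(3-methylbut-2-enyl)-3-(triisopropylsilyloxy)benzyl]-4-oxo-3-[4-(triisopropylsilyloxy)phenyl]butanoate
Conditions: TsOH·H2O (0.2 equiv), acetone/H2O (10:1), 23 °C; crude product used at once
Reagents that add atoms: water, O
Why: Acid-catalysed acetal hydrolysis driven by exchange with acetone; dilute sulfonic acid at room temperature should not hydrate the prenyl alkene or cleave aryl silyl ethers, and the aldehyde is not chromatographed so that C2 has little opportunity to enolise.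

Step 15
Reactants: 25 methyl (2R,3R)-2-[4-(3-methylbut-2-enyl)-3-(triisopropylsilyloxy)benzyl]-4-oxo-3-[4-(triisopropylsilyloxy)phenyl]butanoate
Product: 26 (2R,3R)-4-methoxy-3-[4-(3-methylbut-2-enyl)-3-(triisopropylsilyloxy)benzyl]-4-oxo-2-[4-(triisopropylsilyloxy)phenyl]butanoic acid
Conditions: NaClO2, NaH2PO4, 2-methylbut-2-ene (30 equiv), t-BuOH/THF/H2O, 0 → 23 °C
Reagents that add atoms: sodium chlorite, [Na+].[O-]Cl=O
Why: Pinnick oxidation; chlorous acid oxidises the aldehyde at pH 3–4 without enolisation, and the large excess of 2-methylbut-2-ene traps hypochlorous acid before it can attack the prenyl group or the silyloxyarenes.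

Step 16
Reactants: 26 (2R,3R)-4-methoxy-3-[4-(3-methylbut-2-enyl)-3-(triisopropylsilyloxy)benzyl]-4-oxo-2-[4-(triisopropylsilyloxy)phenyl]butanoic acid
Product: 27 (2R,3R)-2-(4-hydroxyphenyl)-3-[3-hydroxy-4-(3-methylbut-2-enyl)benzyl]-4-methoxy-4-oxobutanoic acid
Conditions: Bu4NF (3 equiv), AcOH (3 equiv), THF, 0 °C; work-up at pH 4
Reagents that add atoms: none
Why: Fluoride-induced cleavage of aryl silyl ethers; acetic acid buffering keeps the medium from deprotonating C3–H, and the absence of strong acid avoids chroman formation from the ortho-prenylphenol.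

## Compound list

1 | 4-iodophenol | Oc1ccc(I)cc1 | starting material
2 | triisopropyl(4-iodophenoxy)silane | CC(C)[Si](Oc1ccc(I)cc1)(C(C)C)C(C)C | intermediate
3 | but-3-enoic acid | C=CCC(=O)O | starting material
4 | (E)-4-[4-(triisopropylsilyloxy)phenyl]but-3-enoic acid | OC(=O)C/C=C/c1ccc(O[Si](C(C)C)(C(C)C)C(C)C)cc1 | intermediate
5 | (R)-4-benzyl-2-oxazolidinone | O=C1N[C@H](Cc2ccccc2)CO1 | starting material
6 | (E)-4-[4-(triisopropylsilyloxy)phenyl]but-3-enoic pivalic anhydride | CC(C)(C)C(=O)OC(=O)C/C=C/c1ccc(O[Si](C(C)C)(C(C)C)C(C)C)cc1 | intermediate (not isolated)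
7 | (R)-4-benzyl-3-{(E)-4-[4-(triisopropylsilyloxy)phenyl]but-3-enoyl}oxazolidin-2-one | O=C(C/C=C/c1ccc(O[Si](C(C)C)(C(C)C)C(C)C)cc1)N1[C@H](Cc2ccccc2)COC1=O | intermediate
8 | 4-bromo-3-hydroxybenzaldehyde | O=Cc1ccc(Br)c(O)c1 | starting material
9 | 4-bromo-3-(triisopropylsilyloxy)benzaldehyde | O=Cc1ccc(Br)c(O[Si](C(C)C)(C(C)C)C(C)C)c1 | intermediate
10 | [4-bromo-3-(triisopropylsilyloxy)phenyl]methanol | OCc1ccc(Br)c(O[Si](C(C)C)(C(C)C)C(C)C)c1 | intermediate
11 | [2-bromo-5-(bromomethyl)phenoxy]triisopropylsilane | BrCc1ccc(Br)c(O[Si](C(C)C)(C(C)C)C(C)C)c1 | intermediate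
12 | sodium (Z)-dienolate of 7 | [Na+].[O-]/C(=C\C=C\c1ccc(O[Si](C(C)C)(C(C)C)C(C)C)cc1)N1[C@H](Cc2ccccc2)COC1=O | intermediate (not isolated)
13 | (R)-4-benzyl-3-{(R,E)-2-[4-bromo-3-(triisopropylsilyloxy)benzyl]-4-[4-(triisopropylsilyloxy)phenyl]but-3-enoyl}oxazolidin-2-one | O=C([C@H](Cc1ccc(Br)c(O[Si](C(C)C)(C(C)C)C(C)C)c1)/C=C/c1ccc(O[Si](C(C)C)(C(C)C)C(C)C)cc1)N1[C@H](Cc2ccccc2)COC1=O | intermediate
14 | lithium (R,E)-2-[4-bromo-3-(triisopropylsilyloxy)benzyl]-4-[4-(triisopropylsilyloxy)phenyl]but-3-eneperoxoate | [Li+].[O-]OC(=O)[C@H](Cc1ccc(Br)c(O[Si](C(C)C)(C(C)C)C(C)C)c1)/C=C/c1ccc(O[Si](C(C)C)(C(C)C)C(C)C)cc1 | intermediate (not isolated)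
15 | (R,E)-2-[4-bromo-3-(triisopropylsilyloxy)benzyl]-4-[4-(triisopropylsilyloxy)phenyl]but-3-enoic acid | OC(=O)[C@H](Cc1ccc(Br)c(O[Si](C(C)C)(C(C)C)C(C)C)c1)/C=C/c1ccc(O[Si](C(C)C)(C(C)C)C(C)C)cc1 | intermediate
16 | methyl (R,E)-2-[4-bromo-3-(triisopropylsilyloxy)benzyl]-4-[4-(triisopropylsilyloxy)phenyl]but-3-enoate | COC(=O)[C@H](Cc1ccc(Br)c(O[Si](C(C)C)(C(C)C)C(C)C)c1)/C=C/c1ccc(O[Si](C(C)C)(C(C)C)C(C)C)cc1 | intermediate
17 | 2-iodobenzene-1,3-diol | Oc1cccc(O)c1I | starting material
18 | methyl (S)-lactate | C[C@H](O)C(=O)OC | starting material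
19 | dimethyl (2R,2'R)-2,2'-[(2-iodo-1,3-phenylene)bis(oxy)]dipropanoate | COC(=O)[C@@H](C)Oc1cccc(O[C@H](C)C(=O)OC)c1I | intermediate
20 | dimethyl (2R,2'R)-2,2'-{[2-(diacetoxy-λ3-iodanyl)-1,3-phenylene]bis(oxy)}dipropanoate | COC(=O)[C@@H](C)Oc1cccc(O[C@H](C)C(=O)OC)c1I(OC(C)=O)OC(C)=O | intermediate
21 | methanol | CO | starting material
22 | methyl (2S,3R,4S)-2-[4-bromo-3-(triisopropylsilyloxy)benzyl]-3-{[2,6-bis((R)-1-methoxy-1-oxopropan-2-yloxy)phenyl](tosyloxy)-λ3-iodanyl}-4-methoxy-4-[4-(triisopropylsilyloxy)phenyl]butanoate | COC(=O)[C@H](Cc1ccc(Br)c(O[Si](C(C)C)(C(C)C)C(C)C)c1)[C@@H](I(OS(=O)(=O)c1ccc(C)cc1)c1c(O[C@H](C)C(=O)OC)cccc1O[C@H](C)C(=O)OC)[C@@H](OC)c1ccc(O[Si](C(C)C)(C(C)C)C(C)C)cc1 | intermediate (not isolated)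
23 | methyl (2R,3R)-2-[4-bromo-3-(triisopropylsilyloxy)benzyl]-4,4-dimethoxy-3-[4-(triisopropylsilyloxy)phenyl]butanoate | COC(=O)[C@H](Cc1ccc(Br)c(O[Si](C(C)C)(C(C)C)C(C)C)c1)[C@@H](C(OC)OC)c1ccc(O[Si](C(C)C)(C(C)C)C(C)C)cc1 | intermediate
24 | methyl (2R,3R)-4,4-dimethoxy-2-[4-(3-methylbut-2-enyl)-3-(triisopropylsilyloxy)benzyl]-3-[4-(triisopropylsilyloxy)phenyl]butanoate | COC(=O)[C@H](Cc1ccc(CC=C(C)C)c(O[Si](C(C)C)(C(C)C)C(C)C)c1)[C@@H](C(OC)OC)c1ccc(O[Si](C(C)C)(C(C)C)C(C)C)cc1 | intermediate
25 | methyl (2R,3R)-2-[4-(3-methylbut-2-enyl)-3-(triisopropylsilyloxy)benzyl]-4-oxo-3-[4-(triisopropylsilyloxy)phenyl]butanoate | COC(=O)[C@H](Cc1ccc(CC=C(C)C)c(O[Si](C(C)C)(C(C)C)C(C)C)c1)[C@@H](C=O)c1ccc(O[Si](C(C)C)(C(C)C)C(C)C)cc1 | intermediate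
26 | (2R,3R)-4-methoxy-3-[4-(3-methylbut-2-enyl)-3-(triisopropylsilyloxy)benzyl]-4-oxo-2-[4-(triisopropylsilyloxy)phenyl]butanoic acid | COC(=O)[C@H](Cc1ccc(CC=C(C)C)c(O[Si](C(C)C)(C(C)C)C(C)C)c1)[C@@H](C(=O)O)c1ccc(O[Si](C(C)C)(C(C)C)C(C)C)cc1 | intermediate
27 | (2R,3R)-2-(4-hydroxyphenyl)-3-[3-hydroxy-4-(3-methylbut-2-enyl)benzyl]-4-methoxy-4-oxobutanoic acid | COC(=O)[C@H](Cc1ccc(CC=C(C)C)c(O)c1)[C@@H](C(=O)O)c1ccc(O)cc1 | target

## Step count and least certain steps

Total step count: 16 (14 on the skeleton of 27, 2 for reagent 20).
Longest linear sequence: 11 steps (steps 1, 2, 3, 7, 8, 9, 12, 13, 14, 15, 16 from 1; the sequence from 8 through steps 4–9 and 12–16 is equally long).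

**Step 12 (key step).** The most likely failure is poor discrimination between the two alkene faces. An E-alkene gives the C3 centre little leverage, and the reagent has not been tested against a branched allylic substituent. Participation of the ester carbonyl at C4 is a lesser concern.

**Step 7.** The most likely failure is proton exchange between product and unreacted dienolate, because the new C3–H lies between the imide and a styrene. That would erode the diastereomer ratio, allow a second alkylation or move the alkene into conjugation; attack through the benzylic gamma carbon is a second possibility. The fallback sets out from 5, 11 and 2 and returns at 13; it separates the alkylation from the styrene. Auxiliary 5 is acylated (n-BuLi, (E)-but-2-enoyl chloride, THF, −78 °C) to (R)-4-benzyl-3-[(E)-but-2-enoyl]oxazolidin-2-one F1. Its sodium dienolate (NaN(SiMe3)2, −78 °C) is alkylated at the alpha carbon with 11 to (R)-4-benzyl-3-{(R)-2-[4-bromo-3-(triisopropylsilyloxy)benzyl]but-3-enoyl}oxazolidin-2-one F2, whose C–H is less acidic than that of 13. Triisopropyl(4-vinylphenoxy)silane F3, made from 2 by Stille coupling with tributyl(vinyl)stannane and Pd(PPh3)4, is joined to F2 by cross-metathesis with the second-generation Grubbs catalyst (H2IMes)(PCy3)Cl2Ru=CHPh, giving the E-styrene 13 under neutral conditions.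

**Step 8.** The most likely failure is partial loss of the aryl silyl ethers to hydroxide, or base-induced drift at C3 (epimerisation or alkene migration) if the cleavage is slow. The fallback sets out from 13 and returns at 16, replacing hydrolysis by thiolysis. LiSEt (from EtSH and n-BuLi, THF, 0 °C), a strong nucleophile but a weak base, opens the imide to S-ethyl (R,E)-2-[4-bromo-3-(triisopropylsilyloxy)benzyl]-4-[4-(triisopropylsilyloxy)phenyl]but-3-enethioate F4. AgO2CCF3 in methanol then converts the thioester directly into 16, bypassing acid 15 and aqueous base.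

**Step 13.** The most likely failure is coupling through the substituted allyl terminus (reverse prenyl isomer), or slow oxidative addition next to the bulky silyl ether with competing consumption of the zinc reagent. The fallback sets out from 23 and returns at 24, building the prenyl group in two stages. Stille coupling of 23 with allyltributylstannane (Pd(PPh3)4, toluene, 100 °C) gives methyl (2R,3R)-2-[4-allyl-3-(triisopropylsilyloxy)benzyl]-4,4-dimethoxy-3-[4-(triisopropylsilyloxy)phenyl]butanoate F5; the allyl group has no regiochemical ambiguity. Cross-metathesis of F5 with excess 2-methylbut-2-ene and the second-generation Grubbs catalyst (H2IMes)(PCy3)Cl2Ru=CHPh then converts allyl into prenyl to give 24.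

**Step 14.** The most likely failure is epimerisation at C2 by acid-catalysed enolisation of the alpha-aryl aldehyde while the hindered acetal hydrolyses slowly; prolonged acid exposure could also hydrate the prenyl alkene. The fallback sets out from 23 and returns at 26, unveiling the acid before the prenyl group is present so that a short, cold, stronger hydrolysis is possible. Acetal 23 is cleaved with CF3CO2H/H2O in CHCl3 at 0 °C to methyl (2R,3R)-2-[4-bromo-3-(triisopropylsilyloxy)benzyl]-4-oxo-3-[4-(triisopropylsilyloxy)phenyl]butanoate F6. Pinnick oxidation gives (2R,3R)-3-[4-bromo-3-(triisopropylsilyloxy)benzyl]-4-methoxy-4-oxo-2-[4-(triisopropylsilyloxy)phenyl]butanoic acid F7. The prenyl group is then introduced on the free acid by Stille coupling with tributyl(3-methylbut-2-enyl)stannane and Pd(PPh3)4 in DMF, since the neutral tin reagent tolerates a carboxylic acid, giving 26.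

## Further compounds

F1 | step 7 | (R)-4-benzyl-3-[(E)-but-2-enoyl]oxazolidin-2-one | C/C=C/C(=O)N1[C@H](Cc2ccccc2)COC1=O
F2 | step 7 | (R)-4-benzyl-3-{(R)-2-[4-bromo-3-(triisopropylsilyloxy)benzyl]but-3-enoyl}oxazolidin-2-one | O=C([C@H](Cc1ccc(Br)c(O[Si](C(C)C)(C(C)C)C(C)C)c1)C=C)N1[C@H](Cc2ccccc2)COC1=O
F3 | step 7 | triisopropyl(4-vinylphenoxy)silane | C=Cc1ccc(O[Si](C(C)C)(C(C)C)C(C)C)cc1
F4 | step 8 | S-ethyl (R,E)-2-[4-bromo-3-(triisopropylsilyloxy)benzyl]-4-[4-(triisopropylsilyloxy)phenyl]but-3-enethioate | CCSC(=O)[C@H](Cc1ccc(Br)c(O[Si](C(C)C)(C(C)C)C(C)C)c1)/C=C/c1ccc(O[Si](C(C)C)(C(C)C)C(C)C)cc1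
F5 | step 13 | methyl (2R,3R)-2-[4-allyl-3-(triisopropylsilyloxy)benzyl]-4,4-dimethoxy-3-[4-(triisopropylsilyloxy)phenyl]butanoate | COC(=O)[C@H](Cc1ccc(CC=C)c(O[Si](C(C)C)(C(C)C)C(C)C)c1)[C@@H](C(OC)OC)c1ccc(O[Si](C(C)C)(C(C)C)C(C)C)cc1
F6 | step 14 | methyl (2R,3R)-2-[4-bromo-3-(triisopropylsilyloxy)benzyl]-4-oxo-3-[4-(triisopropylsilyloxy)phenyl]butanoate | COC(=O)[C@H](Cc1ccc(Br)c(O[Si](C(C)C)(C(C)C)C(C)C)c1)[C@@H](C=O)c1ccc(O[Si](C(C)C)(C(C)C)C(C)C)cc1
F7 | step 14 | (2R,3R)-3-[4-bromo-3-(triisopropylsilyloxy)benzyl]-4-methoxy-4-oxo-2-[4-(triisopropylsilyloxy)phenyl]butanoic acid | COC(=O)[C@H](Cc1ccc(Br)c(O[Si](C(C)C)(C(C)C)C(C)C)c1)[C@@H](C(=O)O)c1ccc(O[Si](C(C)C)(C(C)C)C(C)C)cc1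
A1 | alternative 1 | (3R,4R)-3-[4-bromo-3-(pivaloyloxy)benzyl]-4-[4-(pivaloyloxy)phenyl]oxolane-2,5-dione (cis) | O1C(=O)[C@H](Cc2ccc(Br)c(OC(=O)C(C)(C)C)c2)[C@@H](C1=O)c3ccc(OC(=O)C(C)(C)C)cc3
A2 | alternative 1 | (2R,3S)-3-[4-bromo-3-(pivaloyloxy)benzyl]-2-[4-(pivaloyloxy)phenyl]oxirane (cis) | O1[C@@H](Cc2ccc(Br)c(OC(=O)C(C)(C)C)c2)[C@H]1c3ccc(OC(=O)C(C)(C)C)cc3
A3 | alternative 2 | (3R,4R)-3-[3-acetoxy-4-(3-methylbut-2-enyl)benzyl]-4-(4-acetoxyphenyl)oxolane-2,5-dione (cis) | O1C(=O)[C@H](Cc2ccc(CC=C(C)C)c(OC(C)=O)c2)[C@@H](C1=O)c3ccc(OC(C)=O)cc3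
A4 | alternative 2 | 3-[3-acetoxy-4-(3-methylbut-2-enyl)benzyl]-4-(4-acetoxyphenyl)furan-2,5-dione | O=C1OC(=O)C(Cc2ccc(CC=C(C)C)c(OC(C)=O)c2)=C1c3ccc(OC(C)=O)cc3
A5 | alternative 3 | 4-methyl 1-[2-(trimethylsilyl)ethyl] (2R,3R)-2-[4-(tert-butyldimethylsilyloxy)phenyl]-3-[3-(tert-butyldimethylsilyloxy)-4-(3-methylbut-2-enyl)benzyl]butanedioate | COC(=O)[C@H](Cc1ccc(CC=C(C)C)c(O[Si](C)(C)C(C)(C)C)c1)[C@@H](C(=O)OCC[Si](C)(C)C)c1ccc(O[Si](C)(C)C(C)(C)C)cc1
A6 | alternative 3 | 4-methyl 1-[2-(trimethylsilyl)ethyl] (S)-2-[4-(tert-butyldimethylsilyloxy)phenyl]-3-methylidenebutanedioate | COC(=O)C(=C)[C@@H](C(=O)OCC[Si](C)(C)C)c1ccc(O[Si](C)(C)C(C)(C)C)cc1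
A7 | alternative 3 | [3-(tert-butyldimethylsilyloxy)-4-(3-methylbut-2-enyl)phenyl]boronic acid | OB(O)c1ccc(CC=C(C)C)c(O[Si](C)(C)C(C)(C)C)c1
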